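## Retrosynthetic overview

1. Rings: A/B = left chromone, C = pyran, D = 1,3-dioxane, E = dihydropyranone, F/G = right 2H-chromene. The two ketal carbons and the CH–CH bond joining the halves are disconnected together, giving an achiral pyrano[4,3-b]chromenylium precursor 22 (rings A–C) and a 3-acetoacetylchroman-4-one 16 (rings F/G).
2. Ring F carries the strategy. Its C-3 is the central carbon of a masked tricarbonyl array (C-4 oxygen, the ring-E C=O, C-2 one hydride below a formyl carbon), and O-1 sits on the arene carbon ortho to the C-4 carbon and para to the 6-oxygen. Ring F is therefore made as a 3-acylchromone from a 2-bromoaroyl chloride and an enamine carbon by C-aroylation plus O-arylation, with the second carbonyl locked in a 3-methylisoxazole (masked acetoacetyl), then 1,4-reduced and unmasked.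
3. Rings C and B: the same acid chloride acylates the enaminone of acetylacetone monoketal; acid closes the 4-pyranone (ring C), then benzyloxide addition and O-arylation close ring B.
4. Rings A and G are one building block (6) from opianic acid: bromination para to the 2-methoxy group, methyl-to-benzyl exchange, oxidation, acid chloride.
5. Order of ring formation: F (step 8); C (step 13); B (step 14); D and E (step 15).

Key step: step 8

Assumption: the cis-fused arrangement of the two centres formed last (ring-fusion CH and second ketal carbon) is taken to be the thermodynamically preferred one, since the compound is isolated in this form; the enantiomer of the phosphoric acid in step 15 is to be matched to the required configuration by a pilot run.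

## Route

Step 1
Reactants: 1 opianic acid (6-formyl-2,3-dimethoxybenzoic acid)
Product: 2 5-bromo-6-formyl-2,3-dimethoxybenzoic acid
Conditions: Br2, AcOH, 25 °C
Reagents that add atoms: bromine, BrBr
Why: Electrophilic aromatic bromination should go para to the 2-methoxy group and ortho to the formyl carbon (masked as a lactol in the hydroxyphthalide tautomer), because the other free position is para to the carboxyl carbon and deactivated.

Step 2
Reactants: 2 5-bromo-6-formyl-2,3-dimethoxybenzoic acid
Product: 3 5-bromo-6-formyl-2,3-dihydroxybenzoic acid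
Conditions: BBr3, CH2Cl2, −78 to 25 °C; then H2O
Reagents that add atoms: none
Why: Lewis-acid cleavage of both aryl methyl ethers (BBr3 demethylation) is placed here, before any sensitive group exists.

Step 3
Reactants: 3 5-bromo-6-formyl-2,3-dihydroxybenzoic acid
Product: 4 benzyl 2,3-bis(benzyloxy)-5-bromo-6-formylbenzoate
Conditions: BnBr, K2CO3, DMF, 60 °C
Reagents that add atoms: benzyl bromide, BrCc1ccccc1
Why: Williamson alkylation of the two phenoxides and of the carboxylate gives a protecting-group set that one hydrogenolysis removes at the end.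

Step 4
Reactants: 4 benzyl 2,3-bis(benzyloxy)-5-bromo-6-formylbenzoate
Product: 5 3,4-bis(benzyloxy)-2-[(benzyloxy)carbonyl]-6-bromobenzoic acid
Conditions: NaClO2, NaH2PO4, 2-methylbut-2-ene, t-BuOH/H2O, 25 °C
Reagents that add atoms: sodium chlorite, [Na+].[O-]Cl=O
Why: Pinnick oxidation converts the hindered aldehyde to the acid without touching benzyl ethers or the electron-rich ring (hypochlorite is scavenged).

Step 5
Reactants: 5 3,4-bis(benzyloxy)-2-[(benzyloxy)carbonyl]-6-bromobenzoic acid
Product: 6 benzyl 2,3-bis(benzyloxy)-5-bromo-6-(chlorocarbonyl)benzoate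
Conditions: (COCl)2, DMF (cat.), CH2Cl2, 0 to 25 °C; used at once
Reagents that add atoms: oxalyl chloride, O=C(Cl)C(=O)Cl
Why: Acid chloride formation under Vilsmeier-type catalysis gives the common 2-bromoaroyl electrophile for both halves.

Step 6
Reactants: 7 3,5-dimethylisoxazole
Product: 9 2-(3-methylisoxazol-5-yl)acetaldehyde, via lateral lithio species 8 (not isolated)
Conditions: n-BuLi, THF, −78 °C; DMF, −78 to 0 °C; then H2O
Reagents that add atoms: N,N-dimethylformamide, CN(C)C=O
Why: Lateral lithiation of 3,5-dimethylisoxazole occurs at the more acidic 5-methyl group, and formylation of the carbanion with DMF gives the homologous aldehyde.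

Step 7
Reactants: 9 2-(3-methylisoxazol-5-yl)acetaldehyde
Product: 10 (E)-1-[2-(3-methylisoxazol-5-yl)ethenyl]pyrrolidine
Conditions: pyrrolidine, MgSO4, CH2Cl2, 0 to 25 °C; used crude
Reagents that add atoms: pyrrolidine, C1CCNC1
Why: Enamine condensation of an arylacetaldehyde with a secondary amine gives the conjugated (E)-enamine, whose β-carbon is the future C-3.

Step 8
Reactants: 10 (E)-1-[2-(3-methylisoxazol-5-yl)ethenyl]pyrrolidine; 6 benzyl 2,3-bis(benzyloxy)-5-bromo-6-(chlorocarbonyl)benzoate
Product: 13 benzyl 6,7-bis(benzyloxy)-3-(3-methylisoxazol-5-yl)-4-oxo-4H-chromene-5-carboxylate, via C-acylated enamine 11 (not isolated), via formyl enolate 12 (not isolated)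
Conditions: Cs2CO3, 1,4-dioxane, 0 to 25 °C; then H2O (5 equiv), CuI (10 mol %), 1,10-phenanthroline (20 mol %), 90 °C, same pot
Reagents that add atoms: water, O
Why: The enamine β-carbon is acylated by the aroyl chloride (Stork enamine acylation; N-acylation is reversible and the C-acylated vinylogous amide is the sink), which makes the C-3 to C-4 bond. Water and carbonate then replace pyrrolidine by addition–elimination to give formyl enolate 12, and its oxygen is delivered to the ortho C–Br carbon by an Ullmann-type O-arylation (monovalent copper, oxidative addition from the chelated enolate, reductive elimination), which makes the O-1 to C-8a bond and closes the 4-pyranone ring as a six-membered ring by exo-type ipso substitution. The closest known reaction type is the one-pot C-acylation/O-arylation of β-dicarbonyl and aminoacrylate donors with 2-halobenzoyl chlorides that gives chromones and 4-quinolones. No stereocentre is formed. The step needs C- over N-acylation (secured by the enamine) and ring closure through the formyl oxygen only, which is secured because the second carbonyl of the future triketone is locked as the isoxazole ring oxygen; the bromine position was fixed in step 1. One pot thus joins the arene to the masked triketide, closes ring F at the chromone oxidation level and delivers all fourteen skeletal carbons of the right-hand half.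

Step 9
Reactants: 13 benzyl 6,7-bis(benzyloxy)-3-(3-methylisoxazol-5-yl)-4-oxo-4H-chromene-5-carboxylate
Product: 14 benzyl 6,7-bis(benzyloxy)-3-(3-methylisoxazol-5-yl)-4-oxochromane-5-carboxylate (racemic)
Conditions: LiBH(s-Bu)3 (1.05 equiv), THF, −78 °C; then H2O
Reagents that add atoms: none
Why: Conjugate (1,4-) hydride reduction of the 3-heteroaryl chromone, as for isoflavones, brings C-2 to the CH2 level; it is done before unmasking so that no amine ever meets an electrophilic chromone C-2 (the C-3 centre is lost again later).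

Step 10
Reactants: 14 benzyl 6,7-bis(benzyloxy)-3-(3-methylisoxazol-5-yl)-4-oxochromane-5-carboxylate
Product: 16 benzyl 6,7-bis(benzyloxy)-4-oxo-3-(3-oxobutanoyl)chromane-5-carboxylate, via primary enaminone 15 (not isolated)
Conditions: Mo(CO)6, MeCN/H2O, 80 °C; then 1 M HCl, THF, 25 °C
Reagents that add atoms: water, O
Why: Reductive N–O cleavage of the isoxazole by zerovalent molybdenum gives the β-amino enone, and mild acid hydrolysis (kept at 25 °C to avoid cyclodehydration to a 4-pyranone) releases the 1,3,5-triketone, which exists as enol tautomers.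

Step 11
Reactants: 17 pentane-2,4-dione
Product: 18 1-(2-methyl-1,3-dioxolan-2-yl)propan-2-one
Conditions: HOCH2CH2OH (1 equiv), p-TsOH (cat.), toluene, reflux, Dean–Stark; distillation
Reagents that add atoms: ethane-1,2-diol, OCCO
Why: Acid-catalysed monoketalisation of the diketone masks one carbonyl so that the other reacts as a simple methyl ketone.

Step 12
Reactants: 18 1-(2-methyl-1,3-dioxolan-2-yl)propan-2-one
Product: 19 (E)-4-(dimethylamino)-1-(2-methyl-1,3-dioxolan-2-yl)but-3-en-2-one
Conditions: Me2NCH(OMe)2, toluene, 100 °C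
Reagents that add atoms: N,N-dimethylformamide dimethyl acetal, COC(OC)N(C)C
Why: Enaminone formation with the formamide acetal occurs at the methyl group, the methylene being neopentyl-like and hindered.

Step 13
Reactants: 19 (E)-4-(dimethylamino)-1-(2-methyl-1,3-dioxolan-2-yl)but-3-en-2-one; 6 benzyl 2,3-bis(benzyloxy)-5-bromo-6-(chlorocarbonyl)benzoate
Product: 21 benzyl 2,3-bis(benzyloxy)-5-bromo-6-(6-methyl-4-oxo-4H-pyran-3-carbonyl)benzoate, via C-acylated enaminone 20 (not isolated)
Conditions: Et3N, CH2Cl2, 0 to 25 °C; then 2 M HCl, THF, 25 °C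
Reagents that add atoms: water, O
Why: C-acylation of the enaminone α-carbon, then acid deketalisation and 6-endo addition–elimination of the new enol oxygen at the aminomethylene carbon (loss of dimethylamine), is the standard 4-pyranone synthesis from aminomethylene tricarbonyl compounds.

Step 14
Reactants: 21 benzyl 2,3-bis(benzyloxy)-5-bromo-6-(6-methyl-4-oxo-4H-pyran-3-carbonyl)benzoate
Product: 22 benzyl 1,7,8-tris(benzyloxy)-3-methyl-10-oxo-1H,10H-pyrano[4,3-b]chromene-9-carboxylate (racemic)
Conditions: BnOH (3 equiv), Cs2CO3, CuI (10 mol %), 1,10-phenanthroline (20 mol %), 1,4-dioxane, 80 °C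
Reagents that add atoms: benzyl alcohol, OCc1ccccc1
Why: Oxa-Michael addition of benzyloxide to the doubly activated C-2 of the 3-aroyl-4-pyranone gives a β-diketone enolate, which undergoes Ullmann-type O-arylation through the pyranone oxygen (the formyl-level carbon is capped as the acetal, so only this oxygen can close ring B); benzyl alcohol makes transesterification degenerate.

Step 15
Reactants: 22 benzyl 1,7,8-tris(benzyloxy)-3-methyl-10-oxo-1H,10H-pyrano[4,3-b]chromene-9-carboxylate; 16 benzyl 6,7-bis(benzyloxy)-4-oxo-3-(3-oxobutanoyl)chromane-5-carboxylate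
Product: 26 hexa-O-benzyl derivative of the target, via pyrylium phosphate ion pair 23 (not isolated), via C-1 adduct 24 (not isolated), via enol ether monoketal 25 (not isolated)
Conditions: TRIP (3,3'-bis(2,4,6-triisopropylphenyl)-1,1'-binaphthyl-2,2'-diyl hydrogen phosphate, 10 mol %; enantiomer as required for 26), 5 Å MS, toluene, −20 to 25 °C
Reagents that add atoms: none
Why: Proposed new method: the chiral phosphoric acid ionises the lactol ether to the planar pyrylium/phosphate ion pair 23, and the enol of 16, hydrogen-bonded to the phosphate, adds through its central carbon to one face of C-1 (acetal-type CH, catalyst control); the acid then protonates the methyl enol ether so that the acetyl enol oxygen closes ring D (ketal carbon fixed by the bridge), and the chromanone enol adds reversibly to the resulting β-alkoxy enone (6-endo oxa-Michael, ring E, last two centres cis-fused under thermodynamic control); the closest known reaction types are chiral phosphoric acid catalysed additions of enols to oxocarbenium and benzopyrylium ions and acid-catalysed formation of dioxabicyclo[3.3.1]nonane ketals from 1,3-dicarbonyl compounds.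

Step 16
Reactants: 26 hexa-O-benzyl derivative of the target
Product: 27 CNP0230818.1
Conditions: H2 (1 atm), Pd/C (10 wt %), EtOAc/MeOH, 25 °C
Reagents that add atoms: none
Why: Hydrogenolysis cleaves the four aryl benzyl ethers and two benzyl esters under neutral conditions that should leave the ketals and the tetrasubstituted push–pull alkenes untouched.

## Compound list

1 | opianic acid (6-formyl-2,3-dimethoxybenzoic acid) | O=Cc1ccc(OC)c(OC)c1C(=O)O | starting material
2 | 5-bromo-6-formyl-2,3-dimethoxybenzoic acid | O=Cc1c(Br)cc(OC)c(OC)c1C(=O)O | intermediate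
3 | 5-bromo-6-formyl-2,3-dihydroxybenzoic acid | O=Cc1c(Br)cc(O)c(O)c1C(=O)O | intermediate
4 | benzyl 2,3-bis(benzyloxy)-5-bromo-6-formylbenzoate | O=Cc1c(Br)cc(OCc2ccccc2)c(OCc2ccccc2)c1C(=O)OCc1ccccc1 | intermediate
5 | 3,4-bis(benzyloxy)-2-[(benzyloxy)carbonyl]-6-bromobenzoic acid | OC(=O)c1c(Br)cc(OCc2ccccc2)c(OCc2ccccc2)c1C(=O)OCc1ccccc1 | intermediate
6 | benzyl 2,3-bis(benzyloxy)-5-bromo-6-(chlorocarbonyl)benzoate | ClC(=O)c1c(Br)cc(OCc2ccccc2)c(OCc2ccccc2)c1C(=O)OCc1ccccc1 | intermediate
7 | 3,5-dimethylisoxazole | Cc1cc(C)on1 | starting material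
8 | [(3-methylisoxazol-5-yl)methyl]lithium | [Li]Cc1cc(C)no1 | intermediate (not isolated)
9 | 2-(3-methylisoxazol-5-yl)acetaldehyde | O=CCc1cc(C)no1 | intermediate
10 | (E)-1-[2-(3-methylisoxazol-5-yl)ethenyl]pyrrolidine | Cc1cc(/C=C/N2CCCC2)on1 | intermediate
11 | benzyl 2,3-bis(benzyloxy)-5-bromo-6-[2-(3-methylisoxazol-5-yl)-3-(pyrrolidin-1-yl)prop-2-enoyl]benzoate (E/Z mixture) | O=C(C(=CN1CCCC1)c1cc(C)no1)c1c(Br)cc(OCc2ccccc2)c(OCc2ccccc2)c1C(=O)OCc1ccccc1 | intermediate (not isolated)
12 | benzyl 2,3-bis(benzyloxy)-5-bromo-6-[3-hydroxy-2-(3-methylisoxazol-5-yl)prop-2-enoyl]benzoate (formyl enol, present as its caesium enolate) | O=C(C(=CO)c1cc(C)no1)c1c(Br)cc(OCc2ccccc2)c(OCc2ccccc2)c1C(=O)OCc1ccccc1 | intermediate (not isolated)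
13 | benzyl 6,7-bis(benzyloxy)-3-(3-methylisoxazol-5-yl)-4-oxo-4H-chromene-5-carboxylate | O=c1c(-c2cc(C)no2)coc2cc(OCc3ccccc3)c(OCc3ccccc3)c(C(=O)OCc3ccccc3)c12 | intermediate
14 | benzyl 6,7-bis(benzyloxy)-3-(3-methylisoxazol-5-yl)-4-oxochromane-5-carboxylate (racemic) | O=C1C(c2cc(C)no2)COc2cc(OCc3ccccc3)c(OCc3ccccc3)c(C(=O)OCc3ccccc3)c21 | intermediate
15 | benzyl 3-[(Z)-3-aminobut-2-enoyl]-6,7-bis(benzyloxy)-4-oxochromane-5-carboxylate | C/C(N)=C/C(=O)C1COc2cc(OCc3ccccc3)c(OCc3ccccc3)c(C(=O)OCc3ccccc3)c2C1=O | intermediate (not isolated)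
16 | benzyl 6,7-bis(benzyloxy)-4-oxo-3-(3-oxobutanoyl)chromane-5-carboxylate (racemic; drawn as triketone, exists as enols) | CC(=O)CC(=O)C1COc2cc(OCc3ccccc3)c(OCc3ccccc3)c(C(=O)OCc3ccccc3)c2C1=O | intermediate
17 | pentane-2,4-dione | CC(=O)CC(C)=O | starting material
18 | 1-(2-methyl-1,3-dioxolan-2-yl)propan-2-one | CC(=O)CC1(C)OCCO1 | intermediate
19 | (E)-4-(dimethylamino)-1-(2-methyl-1,3-dioxolan-2-yl)but-3-en-2-one | CN(C)/C=C/C(=O)CC1(C)OCCO1 | intermediate
20 | benzyl 2,3-bis(benzyloxy)-5-bromo-6-{2-[(dimethylamino)methylidene]-4-(2-methyl-1,3-dioxolan-2-yl)-3-oxobutanoyl}benzoate | CN(C)C=C(C(=O)CC1(C)OCCO1)C(=O)c1c(Br)cc(OCc2ccccc2)c(OCc2ccccc2)c1C(=O)OCc1ccccc1 | intermediate (not isolated)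
21 | benzyl 2,3-bis(benzyloxy)-5-bromo-6-(6-methyl-4-oxo-4H-pyran-3-carbonyl)benzoate | Cc1cc(=O)c(co1)C(=O)c1c(Br)cc(OCc2ccccc2)c(OCc2ccccc2)c1C(=O)OCc1ccccc1 | intermediate
22 | benzyl 1,7,8-tris(benzyloxy)-3-methyl-10-oxo-1H,10H-pyrano[4,3-b]chromene-9-carboxylate (racemic) | CC1=Cc2oc3cc(OCc4ccccc4)c(OCc4ccccc4)c(C(=O)OCc4ccccc4)c3c(=O)c2C(OCc2ccccc2)O1 | intermediate
23 | 7,8-bis(benzyloxy)-9-[(benzyloxy)carbonyl]-3-methyl-10-oxo-10H-pyrano[4,3-b]chromen-2-ium (cation shown; counter-ion is the chiral phosphate) | Cc1cc2oc3cc(OCc4ccccc4)c(OCc4ccccc4)c(C(=O)OCc4ccccc4)c3c(=O)c2c[o+]1 | intermediate (not isolated)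
24 | C-1 adduct: the pyranochromenone of 22 with the central carbon of triketone 16 in place of the 1-benzyloxy group (C-1 configured as in the target; the other centres labile) | CC1=Cc2oc3cc(OCc4ccccc4)c(OCc4ccccc4)c(C(=O)OCc4ccccc4)c3c(=O)c2[C@@H](O1)C(C(C)=O)C(=O)C1COc2cc(OCc3ccccc3)c(OCc3ccccc3)c(C(=O)OCc3ccccc3)c2C1=O | intermediate (not isolated)
25 | enol ether monoketal: rings A–D closed, ring D holding the enol ether of the acetyl group, chromanone side chain still open | C[C@@]12Cc3oc4cc(OCc5ccccc5)c(OCc5ccccc5)c(C(=O)OCc5ccccc5)c4c(=O)c3[C@@H](O1)C(C(=O)C1COc3cc(OCc4ccccc4)c(OCc4ccccc4)c(C(=O)OCc4ccccc4)c3C1=O)=C(C)O2 | intermediate (not isolated)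
26 | hexa-O-benzyl derivative of the target (four phenols as benzyl ethers, two acids as benzyl esters; stereocentres as in the target) | C[C@@]12Cc3oc4cc(OCc5ccccc5)c(OCc5ccccc5)c(C(=O)OCc5ccccc5)c4c(=O)c3[C@@H](O1)[C@H]1C(=O)C3=C(O[C@@]1(C)O2)c1c(cc(OCc2ccccc2)c(OCc2ccccc2)c1C(=O)OCc1ccccc1)OC3 | intermediate
27 | CNP0230818.1 | C[C@@]12Cc3oc4cc(O)c(O)c(C(=O)O)c4c(=O)c3[C@@H](O1)[C@H]1C(=O)C3=C(O[C@@]1(C)O2)c1c(cc(O)c(O)c1C(=O)O)OC3 | target

## Step count and risks

Total steps: 16. Longest linear sequence: 10 steps (1–5, 8, 9, 10, 15, 16).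

Steps most likely to fail:

1. Step 15 (Proposed new method). The planar pyrylium ion may be poorly discriminated by the chiral counter-anion, or the C-1 configuration may erode by reversible loss of the triketone before the ketal locks it. Fallback: from 22 and 16 the same cascade is run with an achiral acid (diphenyl phosphate, toluene, 25 °C), a known acid-catalysed oxocarbenium alkylation and ketalisation. This gives racemic material, that is 26 together with the mirror-image hexabenzyl compound F1. Hydrogenolysis (H2, Pd/C) gives the target together with the enantiomer of the target F2, and the two are separated by chromatography on a chiral stationary phase or by crystallisation of their salts with a cinchona base. The route is rejoined at 27.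

2. Step 14. The benzyloxide adduct may revert faster than copper inserts into the C–Br bond, or intermolecular O-arylation of benzyl alcohol may compete. Fallback: from 18 and 6, the kinetic lithium enolate of 18 (LiN(SiMe3)2, THF, −78 °C) is C-acylated by 6 and the diketone enolate is closed with CuI (DMF, 80 °C) to the 2-substituted chromone ketal F3. Iodination at C-3 (N-iodosuccinimide, cat. CF3CO2H, MeCN) gives the 3-iodochromone F4. Iodine–magnesium exchange (i-PrMgCl·LiCl, THF, −40 °C) and DMF give the 3-formylchromone ketal F5. Treatment with p-TsOH in benzyl alcohol/toluene removes the dioxolane; the freed enol closes onto the aldehyde and the lactol is benzylated in situ, which returns 22.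

3. Step 10. The liberated enaminone nitrogen may condense with the C-4 carbonyl (pyridone formation) faster than it hydrolyses. Fallback: from 19 and 6, the C-acylated enaminone 20 is treated not with acid but with H2O, Cs2CO3 and CuI (conditions of step 8). This closes the chromone through the formyl oxygen to the 3-acylchromone ketal F6; the isomer closed through the ketone oxygen has to be removed. LiBH(s-Bu)3 (THF, −78 °C) gives the chromanone ketal F7, and aqueous HCl/THF frees the ketone, which returns 16 with no nitrogen in the molecule.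

Further compounds
F1 | step 15 | enantiomer of 26 | C[C@]12Cc3oc4cc(OCc5ccccc5)c(OCc5ccccc5)c(C(=O)OCc5ccccc5)c4c(=O)c3[C@H](O1)[C@@H]1C(=O)C3=C(O[C@]1(C)O2)c1c(cc(OCc2ccccc2)c(OCc2ccccc2)c1C(=O)OCc1ccccc1)OC3
F2 | step 15 | enantiomer of the target 27 | C[C@]12Cc3oc4cc(O)c(O)c(C(=O)O)c4c(=O)c3[C@H](O1)[C@@H]1C(=O)C3=C(O[C@]1(C)O2)c1c(cc(O)c(O)c1C(=O)O)OC3
F3 | step 14 | benzyl 6,7-bis(benzyloxy)-2-[(2-methyl-1,3-dioxolan-2-yl)methyl]-4-oxo-4H-chromene-5-carboxylate | CC1(Cc2cc(=O)c3c(C(=O)OCc4ccccc4)c(OCc4ccccc4)c(OCc4ccccc4)cc3o2)OCCO1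
F4 | step 14 | benzyl 6,7-bis(benzyloxy)-3-iodo-2-[(2-methyl-1,3-dioxolan-2-yl)methyl]-4-oxo-4H-chromene-5-carboxylate | CC1(Cc2oc3cc(OCc4ccccc4)c(OCc4ccccc4)c(C(=O)OCc4ccccc4)c3c(=O)c2I)OCCO1
F5 | step 14 | benzyl 6,7-bis(benzyloxy)-3-formyl-2-[(2-methyl-1,3-dioxolan-2-yl)methyl]-4-oxo-4H-chromene-5-carboxylate | CC1(Cc2oc3cc(OCc4ccccc4)c(OCc4ccccc4)c(C(=O)OCc4ccccc4)c3c(=O)c2C=O)OCCO1
F6 | step 10 | benzyl 6,7-bis(benzyloxy)-3-[(2-methyl-1,3-dioxolan-2-yl)acetyl]-4-oxo-4H-chromene-5-carboxylate | CC1(CC(=O)c2coc3cc(OCc4ccccc4)c(OCc4ccccc4)c(C(=O)OCc4ccccc4)c3c2=O)OCCO1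
F7 | step 10 | benzyl 6,7-bis(benzyloxy)-3-[(2-methyl-1,3-dioxolan-2-yl)acetyl]-4-oxochromane-5-carboxylate (racemic) | CC1(CC(=O)C2COc3cc(OCc4ccccc4)c(OCc4ccccc4)c(C(=O)OCc4ccccc4)c3C2=O)OCCO1
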